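**Plan**
- Retrosynthesis: the cyclohexadienone (filicinic) ring is cut at C-4–C-5 and at C-2–C-3 (C-1 = ring C=O, C-2 = butanoyl-bearing carbon, C-4 = carbon bearing the CH2 bridge, C-6 = CMe2). C-3/C-4 with the bridge and the arene become an aryl δ-lactone (a 3,4-dihydrocoumarin, a ring absent from the target); C-5/C-6/C-1/C-2 with the ring butanoyl group become 3,3-dimethyl-6-propylpyran-2,4-dione.
- Enabling features: the quaternary C-6 between the C-1 and C-5 carbonyl carbons makes the pyrandione a non-enolisable acyl donor whose leaving group is the β-diketonate of C-2. The phenolic oxygen ortho to the CH2 bridge can be tied to C-3 as an activated aryl ester.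
- Forward order: the benzene ring is present from the start (5,7-dihydroxycoumarin), the lactone ring is carried as a temporary ring, and the cyclohexadienone ring is closed last by a one-flask Claisen acylation/Dieckmann ring switch that opens both lactones and loses no atom.
- Regiochemistry: the OMe para to the bridge is O-7 of the coumarin. Methyl and butanoyl then fill C-6 and C-8, and either placement gives the same target because lactone opening makes the two oxygens beside the bridge equivalent.
- Stereochemistry: the target has no stereocentre; the one sp3 methine formed on the way (C-3 of the acylated lactone) ends as an sp2 ring carbon.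

Key step: step 8

Remark: the target is handled as the enol tautomer drawn in its SMILES; 5,7-dihydroxycoumarin and tert-butyl acetoacetate are taken as the commercial starting materials.

**Route**

Step 1
Reactants: 1 5,7-dihydroxy-2H-chromen-2-one
Product: 2 5-hydroxy-7-methoxy-2H-chromen-2-one
Conditions: MeI (1.05 equiv), K2CO3 (1.0 equiv), acetone, 23 °C
Reagents that add atoms: iodomethane (CI)
Why: Williamson ether synthesis under limiting base and electrophile should methylate the 7-OH, the more acidic and less hindered phenol (para to the enoate-bearing C-4a, whereas the 5-OH sits beside the peri C-4 hydrogen), and leave the 5-OH free.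

Step 2
Reactants: 2 5-hydroxy-7-methoxy-2H-chromen-2-one
Product: 3 5-hydroxy-7-methoxy-2-oxo-2H-chromene-6-carbaldehyde
Conditions: MgCl2 (2 equiv), Et3N (4 equiv), (CH2O)n (6 equiv), MeCN, reflux; 1 M HCl
Reagents that add atoms: paraformaldehyde (as formaldehyde, C=O)
Why: Magnesium-mediated ortho-formylation of the phenol delivers formaldehyde inside the magnesium phenoxide to C-6, the only free ortho carbon, and a second formaldehyde oxidises the benzylic alkoxide to the aldehyde by hydride transfer; substitution at C-8 would be harmless, since both sites lie between the methoxy group and an oxygen that ends as a free phenol.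

Step 3
Reactants: 3 5-hydroxy-7-methoxy-2-oxo-2H-chromene-6-carbaldehyde
Product: 4 5-hydroxy-7-methoxy-6-methyl-3,4-dihydro-2H-chromen-2-one
Conditions: H2 (4 atm), Pd/C, AcOH, 50 °C
Reagents that add atoms: none
Why: Heterogeneous catalytic hydrogenation should saturate the C-3–C-4 double bond of the coumarin and hydrogenolyse the electron-rich ortho-hydroxy benzaldehyde through its benzylic alcohol to the methyl group, while the lactone, the aryl ether and the benzene ring stay untouched.

Step 4
Reactants: 4 5-hydroxy-7-methoxy-6-methyl-3,4-dihydro-2H-chromen-2-one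
Product: 5 8-butanoyl-5-hydroxy-7-methoxy-6-methyl-3,4-dihydro-2H-chromen-2-one
Conditions: n-PrCO2H (3 equiv), BF3·OEt2, 80 °C; aq. NaOAc
Reagents that add atoms: butanoic acid (CCCC(=O)O)
Why: Friedel–Crafts acylation can only take place at C-8, the single free ring carbon, which is para to the free phenol and ortho to the methoxy group; any 5-O-butanoate is carried on to the same ketone by a para Fries shift, and BF3 should leave the aryl methyl ether and the lactone intact.

Step 5
Reactants: 6 tert-butyl 3-oxobutanoate
Product: 7 tert-butyl 2,2-dimethyl-3-oxobutanoate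
Conditions: MeI (2.5 equiv), K2CO3 (3 equiv), acetone, reflux
Reagents that add atoms: iodomethane (CI)
Why: Double C-alkylation of the β-keto ester at its doubly activated methylene (acetoacetic ester alkylation) installs the quaternary carbon that later becomes C-6 of the target ring.

Step 6
Reactants: 7 tert-butyl 2,2-dimethyl-3-oxobutanoate
Product: 9 tert-butyl 2,2-dimethyl-3,5-dioxooctanoate, via lithium enolate 8 (not isolated)
Conditions: LiN(SiMe3)2 (2.1 equiv), THF, −78 °C; n-PrCOCl (1.0 equiv), −78 → 0 °C; aq. NH4Cl
Reagents that add atoms: butanoyl chloride (CCCC(=O)Cl)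
Why: Crossed Claisen C-acylation of a ketone enolate by an acid chloride, regiochemically unambiguous because the acetyl methyl is the only enolisable position, with the second equivalent of the non-nucleophilic amide taking up the acidic proton of the β-diketone so that neither retro-Claisen cleavage nor proton quench intervenes.

Step 7
Reactants: 9 tert-butyl 2,2-dimethyl-3,5-dioxooctanoate
Product: 11 3,3-dimethyl-6-propyl-2H-pyran-2,4(3H)-dione, via diketo acid 10 (not isolated)
Conditions: CF3CO2H, CH2Cl2, 0 → 23 °C; then (CF3CO)2O (1.5 equiv), 23 °C; evaporation, short-path distillation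
Reagents that add atoms: none
Why: Acidolysis of the tert-butyl ester and activation of acid 10 as a mixed trifluoroacetic anhydride lead to 6-exo-trig lactonisation by the enol oxygen on C-5, the known cyclodehydration of 3,5-dioxo acids to pyranones, here favoured by the gem-dimethyl (Thorpe–Ingold) effect and stopped at the non-aromatic 2,4-dione because C-3 carries no hydrogen.

Step 8
Reactants: 5 8-butanoyl-5-hydroxy-7-methoxy-6-methyl-3,4-dihydro-2H-chromen-2-one; 11 3,3-dimethyl-6-propyl-2H-pyran-2,4(3H)-dione
Product: 14 aspidin, via trilithium trianion 12 (not isolated), via acylated lactone 13 (not isolated)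
Conditions: LiN(i-Pr)2 (3.1 equiv), THF, −78 °C; 11 (1.05 equiv), −78 → −20 °C; AcOH (1.1 equiv), 23 → 40 °C; 1 M HCl
Reagents that add atoms: none
Why: Proposed new method: in trianion 12 the lactone enolate carbon (lactone C-3) is the least delocalised and least hindered carbanion and should add 1,2 to the enol-ester carbonyl C-2 of 11, a non-enolisable vinylogous anhydride, whose tetrahedral adduct collapses by ring opening to a β-diketonate, while the aryl ketone enolate acts as internal base for the acidic lactone C-3 hydrogen so formed and gives 13. After one proton is returned with AcOH, the central β-diketonate carbon attacks the aryl lactone carbonyl, now a β-keto aryl ester, and expels the phenoxide, and deprotonation of the resulting 2-acylcyclohexane-1,3,5-trione makes the sequence irreversible. The closest known reaction types are the crossed Claisen acylation of ester enolates by enol esters and the anionic annulations of the Hauser–Kraus and Staunton–Weinreb kind, in which a carbanion adds to an acceptor and the ring is then closed by Dieckmann attack on a lactone or ester. The cyclohexadienone ring closes in a 6-exo-trig (enolexo) mode through bond C-2–C-3 (target numbering), after the intermolecular step has made bond C-4–C-5, so that the step is a formal [4+2] annulation in which both lactone rings are opened and no atom is lost. No stereocentre arises, because the sp3 lactone carbon C-3 becomes the sp2 carbon C-4 of the enolised ring. The selectivity needed is attack of the lactone enolate, not of the ketone enolate or the phenoxide, at C-2 and not at C-6 of 11; it should be secured by the two ortho substituents that shield the ketone enolate, by the hard lithium enolate at −78 °C, and by the reversibility of any O-acylation, which the lactone enolate can correct through a six-membered O-to-C acyl shift.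

**Compound list**

1 | 5,7-dihydroxy-2H-chromen-2-one (5,7-dihydroxycoumarin) | Oc1cc(O)c2C=CC(=O)Oc2c1 | starting material
2 | 5-hydroxy-7-methoxy-2H-chromen-2-one | COc1cc(O)c2C=CC(=O)Oc2c1 | intermediate
3 | 5-hydroxy-7-methoxy-2-oxo-2H-chromene-6-carbaldehyde | O=Cc1c(OC)cc2OC(=O)C=Cc2c1O | intermediate
4 | 5-hydroxy-7-methoxy-6-methyl-3,4-dihydro-2H-chromen-2-one | COc1cc2OC(=O)CCc2c(O)c1C | intermediate
5 | 8-butanoyl-5-hydroxy-7-methoxy-6-methyl-3,4-dihydro-2H-chromen-2-one | CCCC(=O)c1c(OC)c(C)c(O)c2CCC(=O)Oc12 | intermediate
6 | tert-butyl 3-oxobutanoate | CC(=O)CC(=O)OC(C)(C)C | starting material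
7 | tert-butyl 2,2-dimethyl-3-oxobutanoate | CC(=O)C(C)(C)C(=O)OC(C)(C)C | intermediate
8 | lithium 4-tert-butoxy-3,3-dimethyl-4-oxobut-1-en-2-olate (lithium enolate of 7, not isolated) | [Li+].[O-]C(=C)C(C)(C)C(=O)OC(C)(C)C | intermediate
9 | tert-butyl 2,2-dimethyl-3,5-dioxooctanoate | CCCC(=O)CC(=O)C(C)(C)C(=O)OC(C)(C)C | intermediate
10 | 2,2-dimethyl-3,5-dioxooctanoic acid (not isolated) | CCCC(=O)CC(=O)C(C)(C)C(O)=O | intermediate
11 | 3,3-dimethyl-6-propyl-2H-pyran-2,4(3H)-dione | CCCC1=CC(=O)C(C)(C)C(=O)O1 | intermediate
12 | trilithium 7-methoxy-6-methyl-8-(1-oxidobut-1-en-1-yl)-4H-chromene-2,5-diolate (phenoxide, lactone enolate and ketone enolate of 5; enolate geometry undefined, not isolated) | CCC=C([O-])c1c(OC)c(C)c([O-])c2CC=C([O-])Oc12.[Li+].[Li+].[Li+] | intermediate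
13 | trilithium salt (phenoxide, C-3 enolate, β-diketonate) of 8-butanoyl-3-(2,2-dimethyl-3,5-dioxooctanoyl)-5-hydroxy-7-methoxy-6-methyl-3,4-dihydro-2H-chromen-2-one (enolate geometry undefined, not isolated) | CCCC([O-])=CC(=O)C(C)(C)C([O-])=C1Cc2c([O-])c(C)c(OC)c(C(=O)CCC)c2OC1=O.[Li+].[Li+].[Li+] | intermediate
14 | aspidin, 2-butanoyl-4-[(3-butanoyl-2,6-dihydroxy-4-methoxy-5-methylphenyl)methyl]-3,5-dihydroxy-6,6-dimethylcyclohexa-2,4-dien-1-one (no stereocentre) | CCCC(=O)C1=C(O)C(Cc2c(O)c(C)c(OC)c(C(=O)CCC)c2O)=C(O)C(C)(C)C1=O | target

**Step count**
Total: 8 steps. Longest linear sequence: 5 steps (steps 1, 2, 3, 4 and 8); the second branch (steps 5, 6, 7) joins in step 8.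

**Steps most likely to fail**

1. Step 8 (proposed new method). What may go wrong: proton transfer from the γ-methylene of 11 to the enolate, competing acylation at the aryl ketone enolate, conjugate addition at C-6 of 11 in place of attack at the enol-ester carbonyl, or a stalled ring closure because the β-keto lactone stays enolised. The fallback uses known reaction types, sets out from 5 and comes back at 14. Compound 5 is added to an excess of the lithium enolate of methyl 2,2-dimethyl-3-oxobutanoate (LiN(i-Pr)2, THF, −78 → 0 °C); this ketone enolate is too weak a base to enolise the lactone or the aryl ketone, and crossed Claisen opening of the lactone should give methyl 7-(3-butanoyl-2,6-dihydroxy-4-methoxy-5-methylphenyl)-2,2-dimethyl-3,5-dioxoheptanoate F1. Polyanion formation with excess LiN(i-Pr)2 (THF, −78 → 0 °C) then places a carbanion on C-6, the only enolisable γ-position because C-2 is quaternary, and Claisen cyclisation onto the ester still closes the same ring last, to 4-[(3-butanoyl-2,6-dihydroxy-4-methoxy-5-methylphenyl)methyl]-3,5-dihydroxy-6,6-dimethylcyclohexa-2,4-dien-1-one F2. O-Butanoylation of the enolised trione (butanoyl chloride, Et3N, CH2Cl2), DMAP-mediated O-to-C acyl shift to the one free ring carbon, and brief K2CO3/MeOH to cleave any phenol ester should then give 14.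

2. Step 1. What may go wrong: poor site selectivity between the two phenols and over-alkylation to the bis ether. The fallback sets out from 1 and comes back at 2. Peracetylation (Ac2O, pyridine) gives 2-oxo-2H-chromene-5,7-diyl diacetate F3. Chemoselective cleavage of the 7-acetate, the ester of the better leaving phenoxide, with PhSH and imidazole in N-methylpyrrolidone gives 7-hydroxy-2-oxo-2H-chromen-5-yl acetate F4. Methylation of the single free phenol (MeI, K2CO3, acetone) gives 7-methoxy-2-oxo-2H-chromen-5-yl acetate F5, and K2CO3/MeOH returns 2.

3. Step 2. What may go wrong: sluggish substitution at the hindered carbon between OH and OMe of a rather electron-poor phenol, with competing condensation of the benzylic alcohol stage to diarylmethanes. The fallback sets out from 2 and comes back at 4. Mannich aminomethylation (aq. CH2O, Me2NH, EtOH, 60 °C) gives 6-[(dimethylamino)methyl]-5-hydroxy-7-methoxy-2H-chromen-2-one F6. Hydrogenation under the conditions of step 3 then hydrogenolyses the benzylic C–N bond of the phenolic Mannich base and saturates C-3–C-4, to give 4.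

**Further compounds**

F1 | step 8 | methyl 7-(3-butanoyl-2,6-dihydroxy-4-methoxy-5-methylphenyl)-2,2-dimethyl-3,5-dioxoheptanoate | COC(=O)C(C)(C)C(=O)CC(=O)CCc1c(O)c(C)c(OC)c(C(=O)CCC)c1O
F2 | step 8 | 4-[(3-butanoyl-2,6-dihydroxy-4-methoxy-5-methylphenyl)methyl]-3,5-dihydroxy-6,6-dimethylcyclohexa-2,4-dien-1-one | O=C1C=C(O)C(Cc2c(O)c(C)c(OC)c(C(=O)CCC)c2O)=C(O)C1(C)C
F3 | step 1 | 2-oxo-2H-chromene-5,7-diyl diacetate | CC(=O)Oc1cc(OC(C)=O)c2C=CC(=O)Oc2c1
F4 | step 1 | 7-hydroxy-2-oxo-2H-chromen-5-yl acetate | CC(=O)Oc1cc(O)cc2OC(=O)C=Cc12
F5 | step 1 | 7-methoxy-2-oxo-2H-chromen-5-yl acetate | CC(=O)Oc1cc(OC)cc2OC(=O)C=Cc12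
F6 | step 2 | 6-[(dimethylamino)methyl]-5-hydroxy-7-methoxy-2H-chromen-2-one | CN(C)Cc1c(OC)cc2OC(=O)C=Cc2c1O
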